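**Retrosynthetic overview**

1. Locants are those of the azulene skeleton of the target (cyclopentane = C1, C2, C3, C3a, C8a; cycloheptene = C3a, C4–C8, C8a); β is the face of the C8a methyl group. End game, backwards: C4 anisoate, C8 acetate (installed with inversion), C6 methyl and C6=C7 built from a C8 ketone.
2. Key disconnection: the C2–C3 bond of the cyclopentane, closed last by a SmI2 Barbier reaction between a primary iodide (C2) and an isobutyryl ketone (C3), two electrophilic carbons joined by polarity reversal. Enabling feature: the fully substituted carbinol C3 (OH, isopropyl) sits next to the unfunctionalised methylene C2, and this bond touches neither ring-fusion atom (C3a, C8a). The trans fusion can therefore be fixed on the cycloheptanone beforehand; a closure at C3a or C8a from a tether would give the cis-fused bicycle.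
3. The two trans side chains (isobutyryl on C3a, iodoethyl and methyl on C8a) come from one conjugate addition/enolate allylation on (S)-4-silyloxy-2-methylcyclohept-2-enone, each new bond anti to its neighbour, followed by double ozonolysis.
4. That enone comes from cyclohepta-1,3-diene: singlet oxygen delivers both ring oxygens (C4, C8) at once as a temporary peroxide bridge, a ring absent from the target, which is opened enantioselectively (Kornblum–DeLaMare).
5. Order of rings: seven-membered ring (bought) → temporary 6,7-dioxabicycle (made in step 1, opened in step 2) → cyclopentane (step 10, the last ring).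

Key step: step 10

Remark: in step 2 the cinchona catalyst is taken to be the pseudoenantiomer that gives the (S)-carbinol (the other gives the antipode); monocyclic ketones are numbered with the ring C=O as C1, and 2-bromo-3-methylbut-1-ene is assumed to be purchasable.

**Route**

Step 1
Reactants: 1 cyclohepta-1,3-diene
Product: 2 (1R,5S)-6,7-dioxabicyclo[3.2.2]non-8-ene (meso endoperoxide)
Conditions: O2, visible light, tetraphenylporphyrin (cat.), CH2Cl2, 0 °C
Reagents that add atoms: dioxygen, O=O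
Why: Singlet-oxygen [4+2] cycloaddition (photooxygenation) across the cisoid diene gives the meso endoperoxide, so both ring oxygens of the target arrive cis in one event.

Step 2
Reactants: 2 (1R,5S)-6,7-dioxabicyclo[3.2.2]non-8-ene
Product: 3 (4S)-4-hydroxycyclohept-2-en-1-one
Conditions: 9-O-acetylcupreidine (10 mol %), CH2Cl2, rt
Reagents that add atoms: none
Why: Enantioselective Kornblum–DeLaMare rearrangement, in which the chiral base removes one of the two enantiotopic bridgehead hydrogens as the O–O bond breaks, so that carbon becomes the ketone (future C8) and the other remains as the (S)-carbinol (future C4) under catalyst control.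

Step 3
Reactants: 3 (4S)-4-hydroxycyclohept-2-en-1-one
Product: 4 (4S)-4-[(tert-butyldimethylsilyl)oxy]cyclohept-2-en-1-one
Conditions: TBSCl, imidazole, DMF, rt
Reagents that add atoms: tert-butyldimethylsilyl chloride, CC(C)(C)[Si](C)(C)Cl
Why: Standard silylation of the secondary alcohol; the bulky silyl ether later directs the conjugate addition.

Step 4
Reactants: 4 (4S)-4-[(tert-butyldimethylsilyl)oxy]cyclohept-2-en-1-one
Product: 5 (4S)-4-[(tert-butyldimethylsilyl)oxy]-2-iodocyclohept-2-en-1-one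
Conditions: I2, pyridine, CH2Cl2, 0 °C to rt
Reagents that add atoms: iodine, II
Why: α-Iodination of the enone by pyridine addition, iodination and elimination (Baylis–Hillman-type α-activation) should give the 2-iodoenone without touching the stereocentre.

Step 5
Reactants: 5 (4S)-4-[(tert-butyldimethylsilyl)oxy]-2-iodocyclohept-2-en-1-one
Product: 6 (4S)-4-[(tert-butyldimethylsilyl)oxy]-2-methylcyclohept-2-en-1-one
Conditions: Me4Sn, Pd2(dba)3 (2.5 mol %), AsPh3, CuI, NMP, 60 °C
Reagents that add atoms: tetramethylstannane, C[Sn](C)(C)C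
Why: Stille cross-coupling of the α-iodoenone installs the methyl group that becomes the angular C8a methyl.

Step 6
Reactants: 6 (4S)-4-[(tert-butyldimethylsilyl)oxy]-2-methylcyclohept-2-en-1-one; 7 2-bromo-3-methylbut-1-ene; 8 3-iodoprop-1-ene (allyl iodide)
Product: 11 (2S,3S,4S)-4-[(tert-butyldimethylsilyl)oxy]-2-methyl-3-(3-methylbut-1-en-2-yl)-2-(prop-2-en-1-yl)cycloheptan-1-one, via silyl enol ether 9 (not isolated), via lithium enolate 10 (not isolated)
Conditions: 7, Mg, THF; then 6, CuBr·SMe2 (20 mol %), TMSCl, HMPA, −78 °C; solvent exchange; MeLi, THF, 0 °C; then 8, HMPA, −78 to 0 °C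
Reagents that add atoms: none
Why: Copper-catalysed conjugate addition of the alkenyl Grignard reagent with TMSCl occurs anti to the γ-silyloxy group (sets C3a), and the regiodefined lithium enolate released by MeLi is C-allylated anti to the new alkenyl group (sets the quaternary C8a); this conjugate addition–enolate alkylation sequence leaves the two side chains trans.

Step 7
Reactants: 11 (2S,3S,4S)-4-[(tert-butyldimethylsilyl)oxy]-2-methyl-3-(3-methylbut-1-en-2-yl)-2-(prop-2-en-1-yl)cycloheptan-1-one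
Product: 12 2-[(1S,2S,3S)-3-[(tert-butyldimethylsilyl)oxy]-1-methyl-2-(2-methylpropanoyl)-7-oxocycloheptyl]acetaldehyde
Conditions: O3, pyridine, CH2Cl2, −78 °C
Reagents that add atoms: ozone, [O-][O+]=O
Why: Ozonolysis cleaves both terminal alkenes, the only C=C bonds present, and unveils the isobutyryl ketone and the acetaldehyde side chain together; pyridine gives the carbonyl compounds directly.

Step 8
Reactants: 12 2-[(1S,2S,3S)-3-[(tert-butyldimethylsilyl)oxy]-1-methyl-2-(2-methylpropanoyl)-7-oxocycloheptyl]acetaldehyde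
Product: 13 (2S,3S,4S)-4-[(tert-butyldimethylsilyl)oxy]-2-(2-hydroxyethyl)-2-methyl-3-(2-methylpropanoyl)cycloheptan-1-one
Conditions: NaBH4 (0.3 equiv), EtOH/CH2Cl2, −78 °C
Reagents that add atoms: none
Why: Chemoselective borohydride reduction of the aldehyde in the presence of two hindered ketones at low temperature.

Step 9
Reactants: 13 (2S,3S,4S)-4-[(tert-butyldimethylsilyl)oxy]-2-(2-hydroxyethyl)-2-methyl-3-(2-methylpropanoyl)cycloheptan-1-one
Product: 14 (2S,3S,4S)-4-[(tert-butyldimethylsilyl)oxy]-2-(2-iodoethyl)-2-methyl-3-(2-methylpropanoyl)cycloheptan-1-one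
Conditions: I2, PPh3, imidazole, CH2Cl2, 0 °C
Reagents that add atoms: iodine, II
Why: Appel iodination of the primary alcohol under neutral conditions that leave the β-silyloxy ketone untouched.

Step 10
Reactants: 14 (2S,3S,4S)-4-[(tert-butyldimethylsilyl)oxy]-2-(2-iodoethyl)-2-methyl-3-(2-methylpropanoyl)cycloheptan-1-one
Product: 15 (3R,3aS,4S,8aS)-4-[(tert-butyldimethylsilyl)oxy]-3-hydroxy-8a-methyl-3-(propan-2-yl)octahydroazulen-8(1H)-one
Conditions: SmI2 (2.5 equiv), HMPA, THF, −78 to 0 °C; then aq. NH4Cl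
Reagents that add atoms: none
Why: Samarium Barbier cyclisation: SmI2/HMPA reduces the primary carbon–iodine bond (radical, then alkylsamarium) and this C2 nucleophile adds to the isobutyryl carbonyl C3, so two electrophilic carbons are joined by polarity reversal. The closest known reaction type is the SmI2-promoted cyclisation of δ-iodo ketones to cyclopentanols. The cyclopentane closes in the 5-exo-trig mode at the carbonyl, and because neither ring-fusion carbon takes part, the trans arrangement of the two side chains is carried unchanged into a trans ring fusion. The new stereocentre C3 is under substrate control: in the ring-forming transition state the isopropyl group should turn to the α face next to H-3a, away from the C3a–C4 bond and the angular methyl group, so that the oxygen ends on the β face. The step needs chemoselectivity for the C3 ketone over the C8 ketone, which is secured by ring size (attack at C8 would give a cyclobutanol) and by the absence of a proton source, so that neither ketone is reduced to an alcohol.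

Step 11
Reactants: 15 (3R,3aS,4S,8aS)-4-[(tert-butyldimethylsilyl)oxy]-3-hydroxy-8a-methyl-3-(propan-2-yl)octahydroazulen-8(1H)-one
Product: 16 (3R,3aS,4S,8aS)-4-[(tert-butyldimethylsilyl)oxy]-3-hydroxy-8a-methyl-3-(propan-2-yl)-2,3,3a,4,5,8a-hexahydroazulen-8(1H)-one
Conditions: IBX, 4-methoxypyridine N-oxide, DMSO, rt
Reagents that add atoms: none
Why: IBX dehydrogenation of the ketone, which can enolise only toward C7 because C8a is quaternary, should give the C6=C7 enone.

Step 12
Reactants: 16 (3R,3aS,4S,8aS)-4-[(tert-butyldimethylsilyl)oxy]-3-hydroxy-8a-methyl-3-(propan-2-yl)-2,3,3a,4,5,8a-hexahydroazulen-8(1H)-one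
Product: 18 (3R,3aS,4S,8aS)-4-[(tert-butyldimethylsilyl)oxy]-3-hydroxy-6,8a-dimethyl-3-(propan-2-yl)-2,3,3a,4,5,8a-hexahydroazulen-8(1H)-one, via silyl enol ether 17 (not isolated)
Conditions: MeMgBr (excess), CuBr·SMe2 (cat.), TMSCl, THF, −78 °C; then Pd(OAc)2, MeCN, rt
Reagents that add atoms: methylmagnesium bromide, C[Mg]Br
Why: Copper-catalysed conjugate addition of the methyl Grignard reagent with TMSCl trapping places the methyl group on C6, and Saegusa–Ito oxidation of the silyl enol ether restores the enone by β-hydride elimination from C6, which erases the transient C6 stereocentre.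

Step 13
Reactants: 18 (3R,3aS,4S,8aS)-4-[(tert-butyldimethylsilyl)oxy]-3-hydroxy-6,8a-dimethyl-3-(propan-2-yl)-2,3,3a,4,5,8a-hexahydroazulen-8(1H)-one
Product: 19 (3R,3aS,4S,8S,8aS)-4-[(tert-butyldimethylsilyl)oxy]-6,8a-dimethyl-3-(propan-2-yl)-1,2,3,3a,4,5,8,8a-octahydroazulene-3,8-diol
Conditions: NaBH4, CeCl3·7H2O, MeOH, −78 °C
Reagents that add atoms: none
Why: Luche 1,2-reduction, in which hydride is expected to add from the α face, anti to the axial angular methyl group on C8a, to give the equatorial 8β-alcohol.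

Step 14
Reactants: 19 (3R,3aS,4S,8S,8aS)-4-[(tert-butyldimethylsilyl)oxy]-6,8a-dimethyl-3-(propan-2-yl)-1,2,3,3a,4,5,8,8a-octahydroazulene-3,8-diol
Product: 20 (3R,3aS,4S,8R,8aS)-4-[(tert-butyldimethylsilyl)oxy]-3-hydroxy-6,8a-dimethyl-3-(propan-2-yl)-1,2,3,3a,4,5,8,8a-octahydroazulen-8-yl acetate
Conditions: AcOH, PPh3, DIAD, toluene, 0 °C to rt
Reagents that add atoms: acetic acid, CC(=O)O
Why: Mitsunobu esterification with acetic acid proceeds by SN2 inversion at C8 from the open α face and should give the 8α-acetate directly; the tertiary C3 alcohol does not react.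

Step 15
Reactants: 20 (3R,3aS,4S,8R,8aS)-4-[(tert-butyldimethylsilyl)oxy]-3-hydroxy-6,8a-dimethyl-3-(propan-2-yl)-1,2,3,3a,4,5,8,8a-octahydroazulen-8-yl acetate
Product: 21 (3R,3aS,4S,8R,8aS)-3,4-dihydroxy-6,8a-dimethyl-3-(propan-2-yl)-1,2,3,3a,4,5,8,8a-octahydroazulen-8-yl acetate
Conditions: HF·pyridine, pyridine, THF, 0 °C to rt
Reagents that add atoms: none
Why: Fluoride-mediated desilylation under buffered acidic conditions, chosen to avoid acetate migration or hydrolysis.

Step 16
Reactants: 21 (3R,3aS,4S,8R,8aS)-3,4-dihydroxy-6,8a-dimethyl-3-(propan-2-yl)-1,2,3,3a,4,5,8,8a-octahydroazulen-8-yl acetate; 22 4-methoxybenzoyl chloride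
Product: 23 (3R,3aS,4S,8R,8aS)-8-acetoxy-3-hydroxy-6,8a-dimethyl-3-(propan-2-yl)-1,2,3,3a,4,5,8,8a-octahydroazulen-4-yl 4-methoxybenzoate (CNP0256979.2)
Conditions: Et3N, DMAP (cat.), CH2Cl2, rt
Reagents that add atoms: none
Why: DMAP-catalysed acylation of the only secondary alcohol (C4) with retention of configuration; the tertiary C3 alcohol is too hindered to react.

**Compound list**

1 | cyclohepta-1,3-diene | C1=CC=CCCC1 | starting material
2 | (1R,5S)-6,7-dioxabicyclo[3.2.2]non-8-ene (meso) | C1CC[C@@H]2OO[C@H]1C=C2 | intermediate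
3 | (4S)-4-hydroxycyclohept-2-en-1-one | O[C@H]1CCCC(=O)C=C1 | intermediate
4 | (4S)-4-[(tert-butyldimethylsilyl)oxy]cyclohept-2-en-1-one | CC(C)(C)[Si](C)(C)O[C@H]1CCCC(=O)C=C1 | intermediate
5 | (4S)-4-[(tert-butyldimethylsilyl)oxy]-2-iodocyclohept-2-en-1-one | CC(C)(C)[Si](C)(C)O[C@H]1CCCC(=O)C(I)=C1 | intermediate
6 | (4S)-4-[(tert-butyldimethylsilyl)oxy]-2-methylcyclohept-2-en-1-one | CC(C)(C)[Si](C)(C)O[C@H]1CCCC(=O)C(C)=C1 | intermediate
7 | 2-bromo-3-methylbut-1-ene | CC(C)C(Br)=C | starting material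
8 | 3-iodoprop-1-ene (allyl iodide) | C=CCI | starting material
9 | (3S,4S)-4-[(tert-butyldimethylsilyl)oxy]-2-methyl-3-(3-methylbut-1-en-2-yl)-1-[(trimethylsilyl)oxy]cyclohept-1-ene | CC(C)(C)[Si](C)(C)O[C@H]1CCCC(O[Si](C)(C)C)=C(C)[C@@H]1C(=C)C(C)C | intermediate
10 | lithium (3S,4S)-4-[(tert-butyldimethylsilyl)oxy]-2-methyl-3-(3-methylbut-1-en-2-yl)cyclohept-1-en-1-olate | CC(C)(C)[Si](C)(C)O[C@H]1CCCC(O[Li])=C(C)[C@@H]1C(=C)C(C)C | intermediate
11 | (2S,3S,4S)-4-[(tert-butyldimethylsilyl)oxy]-2-methyl-3-(3-methylbut-1-en-2-yl)-2-(prop-2-en-1-yl)cycloheptan-1-one | CC(C)(C)[Si](C)(C)O[C@H]1CCCC(=O)[C@@](C)(CC=C)[C@@H]1C(=C)C(C)C | intermediate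
12 | 2-[(1S,2S,3S)-3-[(tert-butyldimethylsilyl)oxy]-1-methyl-2-(2-methylpropanoyl)-7-oxocycloheptyl]acetaldehyde | CC(C)(C)[Si](C)(C)O[C@H]1CCCC(=O)[C@@](C)(CC=O)[C@@H]1C(=O)C(C)C | intermediate
13 | (2S,3S,4S)-4-[(tert-butyldimethylsilyl)oxy]-2-(2-hydroxyethyl)-2-methyl-3-(2-methylpropanoyl)cycloheptan-1-one | CC(C)(C)[Si](C)(C)O[C@H]1CCCC(=O)[C@@](C)(CCO)[C@@H]1C(=O)C(C)C | intermediate
14 | (2S,3S,4S)-4-[(tert-butyldimethylsilyl)oxy]-2-(2-iodoethyl)-2-methyl-3-(2-methylpropanoyl)cycloheptan-1-one | CC(C)(C)[Si](C)(C)O[C@H]1CCCC(=O)[C@@](C)(CCI)[C@@H]1C(=O)C(C)C | intermediate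
15 | (3R,3aS,4S,8aS)-4-[(tert-butyldimethylsilyl)oxy]-3-hydroxy-8a-methyl-3-(propan-2-yl)octahydroazulen-8(1H)-one | CC(C)(C)[Si](C)(C)O[C@H]1CCCC(=O)[C@@]2(C)CC[C@@](O)(C(C)C)[C@H]12 | intermediate
16 | (3R,3aS,4S,8aS)-4-[(tert-butyldimethylsilyl)oxy]-3-hydroxy-8a-methyl-3-(propan-2-yl)-2,3,3a,4,5,8a-hexahydroazulen-8(1H)-one | CC(C)(C)[Si](C)(C)O[C@H]1CC=CC(=O)[C@@]2(C)CC[C@@](O)(C(C)C)[C@H]12 | intermediate
17 | (3R,3aS,4S,8aS)-4-[(tert-butyldimethylsilyl)oxy]-6,8a-dimethyl-3-(propan-2-yl)-8-[(trimethylsilyl)oxy]-1,2,3,3a,4,5,6,8a-octahydroazulen-3-ol (both C6 epimers) | CC(C)(C)[Si](C)(C)O[C@H]1CC(C)C=C(O[Si](C)(C)C)[C@@]2(C)CC[C@@](O)(C(C)C)[C@H]12 | intermediate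
18 | (3R,3aS,4S,8aS)-4-[(tert-butyldimethylsilyl)oxy]-3-hydroxy-6,8a-dimethyl-3-(propan-2-yl)-2,3,3a,4,5,8a-hexahydroazulen-8(1H)-one | CC(C)(C)[Si](C)(C)O[C@H]1CC(C)=CC(=O)[C@@]2(C)CC[C@@](O)(C(C)C)[C@H]12 | intermediate
19 | (3R,3aS,4S,8S,8aS)-4-[(tert-butyldimethylsilyl)oxy]-6,8a-dimethyl-3-(propan-2-yl)-1,2,3,3a,4,5,8,8a-octahydroazulene-3,8-diol | CC(C)(C)[Si](C)(C)O[C@H]1CC(C)=C[C@H](O)[C@@]2(C)CC[C@@](O)(C(C)C)[C@H]12 | intermediate
20 | (3R,3aS,4S,8R,8aS)-4-[(tert-butyldimethylsilyl)oxy]-3-hydroxy-6,8a-dimethyl-3-(propan-2-yl)-1,2,3,3a,4,5,8,8a-octahydroazulen-8-yl acetate | CC(C)(C)[Si](C)(C)O[C@H]1CC(C)=C[C@@H](OC(C)=O)[C@@]2(C)CC[C@@](O)(C(C)C)[C@H]12 | intermediate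
21 | (3R,3aS,4S,8R,8aS)-3,4-dihydroxy-6,8a-dimethyl-3-(propan-2-yl)-1,2,3,3a,4,5,8,8a-octahydroazulen-8-yl acetate | O[C@H]1CC(C)=C[C@@H](OC(C)=O)[C@@]2(C)CC[C@@](O)(C(C)C)[C@H]12 | intermediate
22 | 4-methoxybenzoyl chloride | COc1ccc(cc1)C(Cl)=O | starting material
23 | (3R,3aS,4S,8R,8aS)-8-acetoxy-3-hydroxy-6,8a-dimethyl-3-(propan-2-yl)-1,2,3,3a,4,5,8,8a-octahydroazulen-4-yl 4-methoxybenzoate | COc1ccc(C(=O)O[C@H]2CC(C)=C[C@@H](OC(C)=O)[C@@]3(C)CC[C@@](O)(C(C)C)[C@H]23)cc1 | target

**Step count and risks**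

Total step count: 16. Longest linear sequence: 16 steps, from cyclohepta-1,3-diene 1.

Steps most likely to fail:

Step 10 (key step). What may go wrong: the alkylsamarium may be protonated before it adds, so that iodine is simply lost, or the facial discrimination at the carbonyl may be poor. The fallback sets out from keto aldehyde 12 and returns at 15. Compound 12 is treated with SmI2 in THF at −78 °C, a ketyl–carbonyl pinacol cyclisation that joins the aldehyde and ketone carbons directly and should give the cis-diol (2S,3R,3aS,4S,8aS)-4-[(tert-butyldimethylsilyl)oxy]-2,3-dihydroxy-8a-methyl-3-(propan-2-yl)octahydroazulen-8(1H)-one F2. The secondary hydroxyl alone is converted with phenyl chlorothionoformate and pyridine into O-[(2S,3R,3aS,4S,8aS)-4-[(tert-butyldimethylsilyl)oxy]-3-hydroxy-8a-methyl-8-oxo-3-(propan-2-yl)decahydroazulen-2-yl] O-phenyl carbonothioate F3. Barton–McCombie deoxygenation (Bu3SnH, AIBN, toluene, 80 °C) then removes the C2 oxygen to give 15.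

Step 6. What may go wrong: C-allylation of the crowded, fully substituted lithium enolate may be slower than proton transfer, which would scramble the enolate position, or the enolate may react at oxygen. The fallback sets out from 6 and returns at 11. After the same conjugate addition and MeLi cleavage, the enolate 10 is acylated on oxygen with allyl chloroformate to give allyl (3S,4S)-4-[(tert-butyldimethylsilyl)oxy]-2-methyl-3-(3-methylbut-1-en-2-yl)cyclohept-1-en-1-yl carbonate F1. Pd(PPh3)4 in THF then effects the decarboxylative Tsuji allylation: the π-allylpalladium cation and the regiodefined enolate form as an ion pair under neutral conditions and combine at carbon anti to the alkenyl group, giving 11.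

Step 14. What may go wrong: substitution at the neopentyl allylic carbon may be overtaken by elimination or by attack at C6 with allylic transposition, and the step relies on step 13 delivering the β-face alcohol. The fallback sets out from 18 and returns at 20. Enone 18 is reduced under reagent control by Corey–Bakshi–Shibata reduction (oxazaborolidine catalyst, BH3·SMe2, using the catalyst antipode that delivers hydride to the β face) to (3R,3aS,4S,8R,8aS)-4-[(tert-butyldimethylsilyl)oxy]-6,8a-dimethyl-3-(propan-2-yl)-1,2,3,3a,4,5,8,8a-octahydroazulene-3,8-diol F4. This alcohol is acetylated with retention (Ac2O, pyridine, DMAP) to give 20.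

Further compounds
F1 | step 6 | allyl (3S,4S)-4-[(tert-butyldimethylsilyl)oxy]-2-methyl-3-(3-methylbut-1-en-2-yl)cyclohept-1-en-1-yl carbonate | CC(C)(C)[Si](C)(C)O[C@H]1CCCC(OC(=O)OCC=C)=C(C)[C@@H]1C(=C)C(C)C
F2 | step 10 | (2S,3R,3aS,4S,8aS)-4-[(tert-butyldimethylsilyl)oxy]-2,3-dihydroxy-8a-methyl-3-(propan-2-yl)octahydroazulen-8(1H)-one | CC(C)(C)[Si](C)(C)O[C@H]1CCCC(=O)[C@@]2(C)C[C@H](O)[C@@](O)(C(C)C)[C@H]12
F3 | step 10 | O-[(2S,3R,3aS,4S,8aS)-4-[(tert-butyldimethylsilyl)oxy]-3-hydroxy-8a-methyl-8-oxo-3-(propan-2-yl)decahydroazulen-2-yl] O-phenyl carbonothioate | CC(C)(C)[Si](C)(C)O[C@H]1CCCC(=O)[C@@]2(C)C[C@H](OC(=S)Oc3ccccc3)[C@@](O)(C(C)C)[C@H]12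
F4 | step 14 | (3R,3aS,4S,8R,8aS)-4-[(tert-butyldimethylsilyl)oxy]-6,8a-dimethyl-3-(propan-2-yl)-1,2,3,3a,4,5,8,8a-octahydroazulene-3,8-diol | CC(C)(C)[Si](C)(C)O[C@H]1CC(C)=C[C@@H](O)[C@@]2(C)CC[C@@](O)(C(C)C)[C@H]12
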